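**Plan**

- Enabling feature: C2 of the flavanone is bonded to O1 and is para-benzylic to the 4'-hydroxyl of ring B. A 4-hydroxybenzyl ether on the ring A oxygen is therefore a masked para-quinone methide that the enol carbon C3 can attack.
- Retrosynthetic cuts, in order: the protecting groups; C2–C3 of ring C (oxidative 1,6-addition); O1–CH2 (benzylic ether); C4–C4a (Friedel–Crafts acylation of a phloroglucinol unit); C8–CH2 of the flavone (allyl group, Claisen); O7–S of the flavone (sulfation).
- Forward order: apigenin supplies the whole flavone. Its O7 is allylated, the allyl group is moved to C8, O7 is sulfated as the trichloroethyl diester and the allyl group is cut down to an acetic acid. The acid acylates ring A, the ring A phenol is etherified with the ring B benzyl unit, and ring C of the flavanone, the only ring made, is closed last.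
- Stereochemistry: C2 (R) is set during ring closure inside a chiral phosphate ion pair; C3 (S) follows as the trans, diequatorial epimer through enolisation.

Key step: step 11

Remark on the catalyst: the phosphoric acid enantiomer is chosen to deliver the (2R) center.

Remark on the end product: the target is drawn as the free hydrogen sulfate, so it is released from its ammonium salt by proton exchange at the very end and should be kept cold or stored as the salt.

Abbreviation used in names: Fl = 5-(benzyloxy)-2-[4-(benzyloxy)phenyl]-4-oxo-7-{[(2,2,2-trichloroethoxy)sulfonyl]oxy}-4H-chromen-8-yl.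

**Route**

Step 1
Reactants: 1 apigenin; 2 allyl bromide
Product: 3 7-(allyloxy)-5-hydroxy-2-(4-hydroxyphenyl)-4H-chromen-4-one
Conditions: allyl bromide (1.1 equiv), K2CO3 (1.1 equiv), DMF, rt
Reagents that add atoms: allyl bromide, C=CCBr
Why: Williamson etherification in which the 7-hydroxyl, a vinylogous carboxylic acid and the most acidic phenol of apigenin, should be alkylated first when base and halide are limited, the 4'-hydroxyl reacting more slowly and the chelated 5-hydroxyl not at all.

Step 2
Reactants: 3 7-(allyloxy)-5-hydroxy-2-(4-hydroxyphenyl)-4H-chromen-4-one; 4 benzyl bromide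
Product: 5 7-(allyloxy)-5-(benzyloxy)-2-[4-(benzyloxy)phenyl]-4H-chromen-4-one
Conditions: BnBr (3 equiv), K2CO3, Bu4NI (cat.), DMF, 80 °C
Reagents that add atoms: benzyl bromide, BrCc1ccccc1
Why: Exhaustive Williamson benzylation, in which the 4'-hydroxyl reacts readily and the hydrogen-bonded 5-hydroxyl follows on heating with excess bromide and iodide catalysis.

Step 3
Reactants: 5 7-(allyloxy)-5-(benzyloxy)-2-[4-(benzyloxy)phenyl]-4H-chromen-4-one
Product: 6 8-allyl-5-(benzyloxy)-2-[4-(benzyloxy)phenyl]-7-hydroxy-4H-chromen-4-one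
Conditions: N,N-diethylaniline, 200 °C, argon
Reagents that add atoms: none
Why: Aromatic Claisen rearrangement ([3,3]-sigmatropic shift, then tautomerisation), which in 7-allyloxychromones with an alkylated O5 should deliver the allyl group to C8, the ortho position between O7 and the pyrone oxygen, and which creates no stereocenter.

Step 4
Reactants: 6 8-allyl-5-(benzyloxy)-2-[4-(benzyloxy)phenyl]-7-hydroxy-4H-chromen-4-one; 7 2,2,2-trichloroethyl chlorosulfate
Product: 8 8-allyl-5-(benzyloxy)-2-[4-(benzyloxy)phenyl]-4-oxo-4H-chromen-7-yl 2,2,2-trichloroethyl sulfate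
Conditions: Cl3CCH2OSO2Cl, Et3N, DMAP (cat.), THF, 0 °C to rt
Reagents that add atoms: 2,2,2-trichloroethyl chlorosulfate, ClS(=O)(=O)OCC(Cl)(Cl)Cl
Why: Sulfation of a phenol with a protected chlorosulfate under nucleophilic catalysis, which needs no selectivity because the 7-hydroxyl is the only free hydroxyl, and which gives a neutral diester that also keeps O7 from lactonising with the side chain later.

Step 5
Reactants: 8 8-allyl-5-(benzyloxy)-2-[4-(benzyloxy)phenyl]-4-oxo-4H-chromen-7-yl 2,2,2-trichloroethyl sulfate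
Product: 10 (Fl)acetic acid, via arylacetaldehyde 9 (not isolated)
Conditions: OsO4 (1 mol%), Oxone (2KHSO5·KHSO4·K2SO4; 4 equiv KHSO5), DMF, rt
Reagents that add atoms: potassium peroxymonosulfate (active part of Oxone), [K+].[O-]S(=O)(=O)OO
Why: Osmium-catalysed oxidative cleavage of the terminal alkene, in which Oxone cleaves the osmate ester to the aldehyde and oxidises it on to the acid in the same flask, the conjugated, electron-poor pyrone double bond being far less reactive toward OsO4 than the monosubstituted alkene.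

Step 6
Reactants: 11 3,5-bis(benzyloxy)phenol; 12 acetic anhydride
Product: 13 3,5-bis(benzyloxy)phenyl acetate
Conditions: Ac2O, pyridine, DMAP (cat.), CH2Cl2, rt
Reagents that add atoms: acetic anhydride, CC(=O)OC(C)=O
Why: Acetylation of a phenol, which turns one of the three ring A oxygens into a weak donor that decides the site of the following acylation and can later be removed without base.

Step 7
Reactants: 10 (Fl)acetic acid; 13 3,5-bis(benzyloxy)phenyl acetate
Product: 15 3,5-bis(benzyloxy)-2-[(Fl)acetyl]phenyl acetate, via mixed trifluoroacetic anhydride 14 (not isolated)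
Conditions: (CF3CO)2O, H3PO4 (85%, cat.), CH2Cl2, 0 °C to rt
Reagents that add atoms: 3,5-bis(benzyloxy)phenyl acetate, CC(=O)Oc1cc(OCc2ccccc2)cc(OCc2ccccc2)c1
Why: Friedel–Crafts acylation through the mixed trifluoroacetic anhydride, which, as with 5-substituted resorcinol diethers, should attack the position para to one benzyloxy group and ortho to the other (next to the acetoxy group) and not the position between the two ethers, while the sulfate diester and the aryl acetate are stable to the acidic medium.

Step 8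
Reactants: 15 3,5-bis(benzyloxy)-2-[(Fl)acetyl]phenyl acetate
Product: 16 1-[2,4-bis(benzyloxy)-6-hydroxyphenyl]-2-(Fl)ethan-1-one
Conditions: NH4OAc, MeOH/THF/H2O, rt
Reagents that add atoms: none
Why: Neutral ammonium acetate-mediated methanolysis of an aryl acetate activated by the ortho ketone, which spares the sulfate diester and avoids the base-induced acyl shift to the active methylene group (Baker–Venkataraman pathway).

Step 9
Reactants: 16 1-[2,4-bis(benzyloxy)-6-hydroxyphenyl]-2-(Fl)ethan-1-one; 17 4-(bromomethyl)phenyl acetate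
Product: 18 4-({3,5-bis(benzyloxy)-2-[(Fl)acetyl]phenoxy}methyl)phenyl acetate
Conditions: K2CO3, Bu4NI (cat.), acetone, 45 °C
Reagents that add atoms: 4-(bromomethyl)phenyl acetate, CC(=O)Oc1ccc(CBr)cc1
Why: Williamson etherification of the ketone-chelated phenol, the only acidic hydroxyl left, with a reactive benzylic bromide, using a weak carbonate base that should deprotonate the phenol but not the methylene group and leave the aryl acetate and the sulfate diester in place.

Step 10
Reactants: 18 4-({3,5-bis(benzyloxy)-2-[(Fl)acetyl]phenoxy}methyl)phenyl acetate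
Product: 19 1-{2,4-bis(benzyloxy)-6-[(4-hydroxybenzyl)oxy]phenyl}-2-(Fl)ethan-1-one
Conditions: NH4OAc, MeOH/THF/H2O, rt; used promptly
Reagents that add atoms: none
Why: Neutral methanolysis of the aryl acetate, chosen because a strongly basic medium would turn the freed phenol into a phenoxide that expels the ring A phenoxide by 1,6-elimination.

Step 11
Reactants: 19 1-{2,4-bis(benzyloxy)-6-[(4-hydroxybenzyl)oxy]phenyl}-2-(Fl)ethan-1-one
Product: 21 (2R,3S)-5,7-bis(benzyloxy)-3-(Fl)-2-(4-hydroxyphenyl)chroman-4-one, via aryloxy para-quinone methide 20 (not isolated)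
Conditions: graphite-felt anode, Pt cathode, divided cell (Nafion membrane), Bu4NPF6 (0.1 M), CH2Cl2, TRIP [3,3'-bis(2,4,6-triisopropylphenyl)-1,1'-binaphthyl-2,2'-diyl hydrogen phosphate] (10 mol%, its enantiomer selected for 2R), 4 Å MS, −20 °C, controlled potential at the onset of the phenol wave, 2.0 F/mol
Reagents that add atoms: none
Why: Proposed new method: anodic loss of two electrons and two protons from the only free phenol (ring B), eased by its hydrogen bond to the phosphate, should give the aryloxy para-quinone methide 20, which the chiral acid protonates on oxygen to an oxocarbenium-like cation held in a contact ion pair with the chiral phosphate, while the same acid enolises the aryl benzyl ketone so that the enol carbon C3 adds to C2 in a 1,6-fashion, forming C2–C3 and returning the ring B phenol. The closest known reaction types are the anodic benzylic oxidation of para-alkylphenols to quinone methides and chiral phosphoric acid-catalysed 1,6-additions of enols to para-quinone methides, which have not been merged or applied to an aryl 4-hydroxybenzyl ether. Ring C closes in a 6-(enolendo)-exo-trig mode through a chair-like transition state with ring B and the flavone unit equatorial. C2 is controlled by the face of the ion-paired cation that the phosphate leaves open (R expected from the chosen catalyst enantiomer), and C3, which stays enolisable under the acidic conditions, settles trans to it (S) as the diequatorial epimer. The step needs chemoselective oxidation and exclusion of water: ring B holds the only free phenol, the benzyl ethers, the flavone and the sulfate diester oxidise at higher potential, molecular sieves protect the cation from hydrolysis, and limiting the charge to two electrons per molecule guards the product phenol against further oxidation.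

Step 12
Reactants: 21 (2R,3S)-5,7-bis(benzyloxy)-3-(Fl)-2-(4-hydroxyphenyl)chroman-4-one
Product: 23 (2R,3S)-5,7-dihydroxy-3-[5-hydroxy-2-(4-hydroxyphenyl)-4-oxo-7-(sulfooxy)-4H-chromen-8-yl]-2-(4-hydroxyphenyl)chroman-4-one, via ammonium sulfate salt 22 (not isolated)
Conditions: 10% Pd/C, HCO2NH4, MeOH/THF, rt; filtration; Dowex 50WX8 (H+ form), MeOH/H2O, 0 °C
Reagents that add atoms: none
Why: Catalytic transfer hydrogenolysis should cleave the four benzyl ethers and reductively fragment the trichloroethyl ester (loss of chloride and 1,1-dichloroethene) to the sulfate monoester under near-neutral conditions that leave the aryl O–S bond and the two flavanone stereocenters untouched, and proton exchange then gives the free hydrogen sulfate.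

**Compound list**

1 | apigenin | O=c1cc(-c2ccc(O)cc2)oc2cc(O)cc(O)c12 | starting material
2 | allyl bromide | C=CCBr | starting material
3 | 7-(allyloxy)-5-hydroxy-2-(4-hydroxyphenyl)-4H-chromen-4-one | O=c1cc(-c2ccc(O)cc2)oc2cc(OCC=C)cc(O)c12 | intermediate
4 | benzyl bromide | BrCc1ccccc1 | starting material
5 | 7-(allyloxy)-5-(benzyloxy)-2-[4-(benzyloxy)phenyl]-4H-chromen-4-one | O=c1cc(-c2ccc(OCc3ccccc3)cc2)oc2cc(OCC=C)cc(OCc3ccccc3)c12 | intermediate
6 | 8-allyl-5-(benzyloxy)-2-[4-(benzyloxy)phenyl]-7-hydroxy-4H-chromen-4-one | O=c1cc(-c2ccc(OCc3ccccc3)cc2)oc2c(CC=C)c(O)cc(OCc3ccccc3)c12 | intermediate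
7 | 2,2,2-trichloroethyl chlorosulfate | ClS(=O)(=O)OCC(Cl)(Cl)Cl | starting material
8 | 8-allyl-5-(benzyloxy)-2-[4-(benzyloxy)phenyl]-4-oxo-4H-chromen-7-yl 2,2,2-trichloroethyl sulfate | O=c1cc(-c2ccc(OCc3ccccc3)cc2)oc2c(CC=C)c(OS(=O)(=O)OCC(Cl)(Cl)Cl)cc(OCc3ccccc3)c12 | intermediate
9 | (Fl)acetaldehyde | O=CCc1c(OS(=O)(=O)OCC(Cl)(Cl)Cl)cc(OCc2ccccc2)c2c(=O)cc(-c3ccc(OCc4ccccc4)cc3)oc12 | intermediate (not isolated)
10 | (Fl)acetic acid | OC(=O)Cc1c(OS(=O)(=O)OCC(Cl)(Cl)Cl)cc(OCc2ccccc2)c2c(=O)cc(-c3ccc(OCc4ccccc4)cc3)oc12 | intermediate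
11 | 3,5-bis(benzyloxy)phenol | Oc1cc(OCc2ccccc2)cc(OCc2ccccc2)c1 | starting material
12 | acetic anhydride | CC(=O)OC(C)=O | starting material
13 | 3,5-bis(benzyloxy)phenyl acetate | CC(=O)Oc1cc(OCc2ccccc2)cc(OCc2ccccc2)c1 | intermediate
14 | (Fl)acetic trifluoroacetic anhydride | O=C(Cc1c(OS(=O)(=O)OCC(Cl)(Cl)Cl)cc(OCc2ccccc2)c2c(=O)cc(-c3ccc(OCc4ccccc4)cc3)oc12)OC(=O)C(F)(F)F | intermediate (not isolated)
15 | 3,5-bis(benzyloxy)-2-[(Fl)acetyl]phenyl acetate | CC(=O)Oc1cc(OCc2ccccc2)cc(OCc2ccccc2)c1C(=O)Cc1c(OS(=O)(=O)OCC(Cl)(Cl)Cl)cc(OCc2ccccc2)c2c(=O)cc(-c3ccc(OCc4ccccc4)cc3)oc12 | intermediate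
16 | 1-[2,4-bis(benzyloxy)-6-hydroxyphenyl]-2-(Fl)ethan-1-one | Oc1cc(OCc2ccccc2)cc(OCc2ccccc2)c1C(=O)Cc1c(OS(=O)(=O)OCC(Cl)(Cl)Cl)cc(OCc2ccccc2)c2c(=O)cc(-c3ccc(OCc4ccccc4)cc3)oc12 | intermediate
17 | 4-(bromomethyl)phenyl acetate | CC(=O)Oc1ccc(CBr)cc1 | starting material
18 | 4-({3,5-bis(benzyloxy)-2-[(Fl)acetyl]phenoxy}methyl)phenyl acetate | O=C(Cc1c(OS(=O)(=O)OCC(Cl)(Cl)Cl)cc(OCc2ccccc2)c2c(=O)cc(-c3ccc(OCc4ccccc4)cc3)oc12)c1c(OCc2ccccc2)cc(OCc2ccccc2)cc1OCc1ccc(OC(C)=O)cc1 | intermediate
19 | 1-{2,4-bis(benzyloxy)-6-[(4-hydroxybenzyl)oxy]phenyl}-2-(Fl)ethan-1-one | O=C(Cc1c(OS(=O)(=O)OCC(Cl)(Cl)Cl)cc(OCc2ccccc2)c2c(=O)cc(-c3ccc(OCc4ccccc4)cc3)oc12)c1c(OCc2ccccc2)cc(OCc2ccccc2)cc1OCc1ccc(O)cc1 | intermediate (precursor of the key step)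
20 | 1-{2,4-bis(benzyloxy)-6-[(4-oxocyclohexa-2,5-dien-1-ylidene)methoxy]phenyl}-2-(Fl)ethan-1-one | O=C(Cc1c(OS(=O)(=O)OCC(Cl)(Cl)Cl)cc(OCc2ccccc2)c2c(=O)cc(-c3ccc(OCc4ccccc4)cc3)oc12)c1c(OCc2ccccc2)cc(OCc2ccccc2)cc1OC=C1C=CC(=O)C=C1 | intermediate (not isolated)
21 | (2R,3S)-5,7-bis(benzyloxy)-3-(Fl)-2-(4-hydroxyphenyl)chroman-4-one | O=C1c2c(OCc3ccccc3)cc(OCc3ccccc3)cc2O[C@@H](c2ccc(O)cc2)[C@@H]1c1c(OS(=O)(=O)OCC(Cl)(Cl)Cl)cc(OCc2ccccc2)c2c(=O)cc(-c3ccc(OCc4ccccc4)cc3)oc12 | intermediate (product of the key step)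
22 | ammonium (2R,3S)-8-[5,7-dihydroxy-2-(4-hydroxyphenyl)-4-oxochroman-3-yl]-5-hydroxy-2-(4-hydroxyphenyl)-4-oxo-4H-chromen-7-yl sulfate | O=C1c2c(O)cc(O)cc2O[C@@H](c2ccc(O)cc2)[C@@H]1c1c(OS(=O)(=O)[O-])cc(O)c2c(=O)cc(-c3ccc(O)cc3)oc12.[NH4+] | intermediate (not isolated)
23 | (2R,3S)-5,7-dihydroxy-3-[5-hydroxy-2-(4-hydroxyphenyl)-4-oxo-7-(sulfooxy)-4H-chromen-8-yl]-2-(4-hydroxyphenyl)chroman-4-one | O=C1c2c(O)cc(O)cc2O[C@@H](c2ccc(O)cc2)[C@@H]1c1c(OS(=O)(=O)O)cc(O)c2c(=O)cc(-c3ccc(O)cc3)oc12 | target

**Step count and risks**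

Total step count: 12. Longest linear sequence: 11 steps (steps 1–5 and 7–12, from apigenin); step 6 is a one-step side branch.

Steps most likely to fail:

1. Step 11 (new method). The cyclised phenol may be oxidised further (dehydrogenation of ring C), the cationic intermediate may be hydrolysed or fragment to the ring A phenol, and facial selectivity inside the ion pair may be poor. The fallback uses known chemistry and sets out from 16. Amine-catalysed Knoevenagel condensation with 4-hydroxybenzaldehyde (pyrrolidine, AcOH, EtOH, 60 °C) should give the 2'-hydroxy-α-arylchalcone 1-[2,4-bis(benzyloxy)-6-hydroxyphenyl]-2-(Fl)-3-(4-hydroxyphenyl)prop-2-en-1-one F1. Under the same conditions this closes by intramolecular oxa-Michael addition to the thermodynamically preferred trans-2,3-diarylchromanone as a racemate, that is 21 together with its mirror image (2S,3R)-5,7-bis(benzyloxy)-3-(Fl)-2-(4-hydroxyphenyl)chroman-4-one F2. Preparative HPLC on a cellulose carbamate chiral phase separates the two, and the route is rejoined at 21. This variant forms O1–C2 last and makes steps 9 and 10 unnecessary.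

2. Step 7. Acylation may occur between the two benzyl ethers, the mixed anhydride may self-condense through its ketene, and the acid may cause loss or migration of benzyl groups. The fallback sets out from 10 and 11. Carbodiimide esterification (EDC·HCl, DMAP, CH2Cl2) gives the aryl ester 3,5-bis(benzyloxy)phenyl (Fl)acetate F3. A Fries rearrangement with catalytic Sc(OTf)3 in toluene/nitromethane then delivers the acyl group from oxygen to the neighbouring ring carbon, which fixes the regiochemistry by tethering. The route is rejoined at 16, and steps 6 and 8 fall away.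

3. Step 12. Debenzylation may stay incomplete while the flavone 2,3-double bond is reduced, the benzylic C2–O1 bond of ring C may be hydrogenolysed, and the flavanone may epimerise through ring opening in the basic formate medium. The fallback sets out from 21. BCl3 with pentamethylbenzene as cation scavenger (CH2Cl2, −78 °C) removes the four benzyl ethers without any reduction and should give (2R,3S)-5,7-dihydroxy-3-[5-hydroxy-2-(4-hydroxyphenyl)-4-oxo-7-{[(2,2,2-trichloroethoxy)sulfonyl]oxy}-4H-chromen-8-yl]-2-(4-hydroxyphenyl)chroman-4-one F4. Zn dust with HCO2NH4 in MeOH at rt then fragments the trichloroethyl ester to the ammonium salt 22, from which proton exchange gives 23 as in the route.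

**Further compounds**

F1 | step 11 | 1-[2,4-bis(benzyloxy)-6-hydroxyphenyl]-2-(Fl)-3-(4-hydroxyphenyl)prop-2-en-1-one (alkene geometry not controlled, equilibrating) | Oc1cc(OCc2ccccc2)cc(OCc2ccccc2)c1C(=O)C(=Cc1ccc(O)cc1)c1c(OS(=O)(=O)OCC(Cl)(Cl)Cl)cc(OCc2ccccc2)c2c(=O)cc(-c3ccc(OCc4ccccc4)cc3)oc12
F2 | step 11 | (2S,3R)-5,7-bis(benzyloxy)-3-(Fl)-2-(4-hydroxyphenyl)chroman-4-one (enantiomer of 21) | O=C1c2c(OCc3ccccc3)cc(OCc3ccccc3)cc2O[C@H](c2ccc(O)cc2)[C@H]1c1c(OS(=O)(=O)OCC(Cl)(Cl)Cl)cc(OCc2ccccc2)c2c(=O)cc(-c3ccc(OCc4ccccc4)cc3)oc12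
F3 | step 7 | 3,5-bis(benzyloxy)phenyl (Fl)acetate | O=C(Cc1c(OS(=O)(=O)OCC(Cl)(Cl)Cl)cc(OCc2ccccc2)c2c(=O)cc(-c3ccc(OCc4ccccc4)cc3)oc12)Oc1cc(OCc2ccccc2)cc(OCc2ccccc2)c1
F4 | step 12 | (2R,3S)-5,7-dihydroxy-3-[5-hydroxy-2-(4-hydroxyphenyl)-4-oxo-7-{[(2,2,2-trichloroethoxy)sulfonyl]oxy}-4H-chromen-8-yl]-2-(4-hydroxyphenyl)chroman-4-one | O=C1c2c(O)cc(O)cc2O[C@@H](c2ccc(O)cc2)[C@@H]1c1c(OS(=O)(=O)OCC(Cl)(Cl)Cl)cc(O)c2c(=O)cc(-c3ccc(O)cc3)oc12
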